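**Plan** (chromene numbering of the target: O1, C2, C3, C4, C4a, C5, C6, C7, C8, C8a)

- Retrosynthesis: the C8–OH is traced back to its ethyl enol ether; the C5–prenyl bond is cut to give the aromatic 6-chromenol 23; the O1–C2 bond is cut to give the prenyl-para-quinone 21; the benzene ring is cut at C6–C7 and C8–C8a into cyclobutenone 7 (C6, C5, C4a, C8a) and alkynyl ether 11 (C7, C8 and the phenylpropyl side chain).
- Enabling feature: the carbocycle C4a–C5–C6–C7–C8–C8a is a C5-quaternized (dearomatized) phenol whose oxygens on C6 and C8 are meta and flank C7. This is the pattern that results when a 1-alkoxyalkyne inserts into the acyl–vinyl bond of a cyclobutenone.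
- Forward order: benzene ring first (step 4, all six substituents placed), allyl to prenyl, phenol to para-quinone (brings in the C8a oxygen), side-chain ketone, pyran ring by quinone-methide electrocyclization (step 9), C5 quaternary center (step 10), free C8–OH last.
- Stereochemistry: the only stereocenter, C5 (S), is set in step 10 by an enantioselective palladium-catalyzed dearomative prenylation. The silyloxy carbon is a temporary racemic helper that masks the ketone during the ketene chemistry and is oxidized in step 8.

Key step: step 4

Assumption: the sense of asymmetric induction in step 10 cannot be assigned with certainty in advance; the (R,R) ligand is written, and its antipode is used if it should favor the (5R) product. Centers marked (±) are racemic and are all erased by aromatization or oxidation before step 10.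

**Route**

Step 1
Reactants: 1 propanoyl chloride; 2 ethoxyacetylene
Product: 4 (±)-3-ethoxy-4-methylcyclobut-2-en-1-one, via methylketene 3 (not isolated)
Conditions: Et3N, Et2O, 0 °C → rt (1 added slowly to 2 and Et3N)
Reagents that add atoms: none
Why: Triethylamine dehydrochlorinates 1 to methylketene 3, whose carbonyl carbon is attacked by the nucleophilic terminal carbon of the ynol ether in a regioselective ketene–alkyne [2+2] cycloaddition that places ethoxy on C3 and methyl on C4; the medium stays basic so that the kinetic 4-methyl isomer is not equilibrated to the 2-methyl isomer, and the new center is racemic and without consequence.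

Step 2
Reactants: 4 (±)-3-ethoxy-4-methylcyclobut-2-en-1-one; 5 allylmagnesium bromide
Product: 7 (±)-4-methyl-3-(prop-2-en-1-yl)cyclobut-2-en-1-one, via carbinol 6 (not isolated)
Conditions: Et2O, −78 °C; then 1 M HCl, 0 °C
Reagents that add atoms: water, O
Why: 1,2-Addition of the Grignard reagent to the vinylogous ester carbonyl (enolization would require an antiaromatic cyclobutadienolate), followed by acid-induced ionization and hydrolysis of the enol ether, transposes the carbonyl group (Stork–Danheiser sequence) and gives the 3-substituted cyclobutenone; allyl is chosen over prenyl because it adds without allylic transposition and its terminal double bond is a poor ketenophile in step 4.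

Step 3
Reactants: 2 ethoxyacetylene; 8 3-phenylpropanal
Product: 11 (±)-tert-butyl[(1-ethoxy-5-phenylpent-1-yn-3-yl)oxy]dimethylsilane, via lithium ethoxyacetylide 9 (not isolated), via lithium alkoxide 10 (not isolated)
Conditions: nBuLi, THF, −78 °C; 8; then TBSCl, DMF, −78 °C → rt
Reagents that add atoms: tert-butyldimethylsilyl chloride, CC(C)(C)[Si](C)(C)Cl
Why: Acetylide addition to the aldehyde and silylation of the lithium alkoxide in the same flask avoid isolation of the acid-labile alkoxypropargylic alcohol (Meyer–Schuster rearrangement), and the silyloxy carbon carries the future C7 ketone in masked, non-electrophilic form so that the alkyne stays electron-rich for step 4; the carbinol center is racemic and is later oxidized.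

Step 4
Reactants: 7 (±)-4-methyl-3-(prop-2-en-1-yl)cyclobut-2-en-1-one; 11 (±)-tert-butyl[(1-ethoxy-5-phenylpent-1-yn-3-yl)oxy]dimethylsilane
Product: 16 (±)-2-[1-(tert-butyldimethylsilyloxy)-3-phenylpropyl]-3-ethoxy-6-methyl-5-(prop-2-en-1-yl)phenol, via vinylketene 12 (not isolated), via vinylcyclobutenone 13 (not isolated), via dienylketene 14 (not isolated), via cyclohexadienone 15 (not isolated)
Conditions: PhMe, sealed tube, 80 °C, then 100 °C (7 in slight excess)
Reagents that add atoms: none
Why: At 80 °C cyclobutenone 7 undergoes reversible 4π-electrocyclic opening of its carbonyl–C4 bond to vinylketene 12, whose carbonyl carbon is attacked by the nucleophilic β-carbon (future C7) of ynol ether 11 in a regiospecific [2+2] cycloaddition that creates the future C6–C7 and C8–C8a bonds in vinylcyclobutenone 13. A second 4π opening, now of the former acyl–vinyl bond, gives dienylketene 14, and 6π-electrocyclic closure of the ketene carbon onto the propenyl terminus (re-forming the C6–C5 bond that the first opening had broken) followed by enolization of dienone 15 delivers the benzene ring, so that the net change is insertion of the alkyne into the acyl–vinyl bond of 7. This is the Danheiser benzannulation, whose closest precedent is the reaction of 3-alkylcyclobutenones with alkoxy- and siloxyalkynes to give resorcinol monoethers. The six-membered carbocycle is closed by thermal disrotatory 6π-electrocyclization; no stereocenter is created that survives, since the sp3 carbon of 15 and C4 of 7 become aromatic, and the racemic silyloxy carbon is carried along untouched. The step needs regiocontrol in the [2+2] event, which the polarization of the ynol ether secures (ethoxy-bearing carbon to the ketene α-carbon), and chemoselectivity for the alkyne over the allyl double bond, which the far higher ketenophilicity of the electron-rich alkyne secures; all six ring substituents (OH, side chain, OEt, H, allyl, Me) are thereby placed as a single regioisomer.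

Step 5
Reactants: 16 (±)-2-[1-(tert-butyldimethylsilyloxy)-3-phenylpropyl]-3-ethoxy-6-methyl-5-(prop-2-en-1-yl)phenol; 17 2-methylbut-2-ene
Product: 18 (±)-2-[1-(tert-butyldimethylsilyloxy)-3-phenylpropyl]-3-ethoxy-6-methyl-5-(3-methylbut-2-en-1-yl)phenol
Conditions: (H2IMes)(PCy3)Cl2Ru=CHPh (second-generation Grubbs catalyst, 5 mol %), 17/CH2Cl2, 40 °C
Reagents that add atoms: none
Why: Olefin cross-metathesis of the terminal allyl group with a large excess of 2-methylbut-2-ene gives the trisubstituted prenyl olefin, which is inert to further metathesis, with propene as volatile by-product; the hindered free phenol and both ethers are tolerated.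

Step 6
Reactants: 18 (±)-2-[1-(tert-butyldimethylsilyloxy)-3-phenylpropyl]-3-ethoxy-6-methyl-5-(3-methylbut-2-en-1-yl)phenol
Product: 19 (±)-2-[1-(tert-butyldimethylsilyloxy)-3-phenylpropyl]-3-ethoxy-6-methyl-5-(3-methylbut-2-en-1-yl)cyclohexa-2,5-diene-1,4-dione
Conditions: (KO3S)2NO (Fremy's salt, 2.5 equiv), KH2PO4, acetone/H2O, rt
Reagents that add atoms: potassium nitrosodisulfonate (Fremy's salt), [K+].[K+].[O-]S(=O)(=O)N([O])S(=O)(=O)[O-]
Why: Teuber oxidation: the nitroxyl radical abstracts the phenolic hydrogen, a second equivalent traps the aryloxyl radical at the only unsubstituted position (C4, para to the hydroxyl), and loss of imidodisulfonate gives the para-quinone, which introduces the future C8a/O1 oxygen; both ortho positions are blocked, and the buffered medium leaves the silyl ether and the prenyl group untouched.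

Step 7
Reactants: 19 (±)-2-[1-(tert-butyldimethylsilyloxy)-3-phenylpropyl]-3-ethoxy-6-methyl-5-(3-methylbut-2-en-1-yl)cyclohexa-2,5-diene-1,4-dione
Product: 20 (±)-3-ethoxy-2-(1-hydroxy-3-phenylpropyl)-6-methyl-5-(3-methylbut-2-en-1-yl)cyclohexa-2,5-diene-1,4-dione
Conditions: HF (48 % aq.), MeCN, 0 °C
Reagents that add atoms: none
Why: Fluoride cleaves the Si–O bond of the secondary silyl ether, and cold dilute acid leaves the quinone, its ethoxy group and the trisubstituted olefin intact.

Step 8
Reactants: 20 (±)-3-ethoxy-2-(1-hydroxy-3-phenylpropyl)-6-methyl-5-(3-methylbut-2-en-1-yl)cyclohexa-2,5-diene-1,4-dione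
Product: 21 3-ethoxy-6-methyl-5-(3-methylbut-2-en-1-yl)-2-(3-phenylpropanoyl)cyclohexa-2,5-diene-1,4-dione
Conditions: Dess–Martin periodinane, CH2Cl2, 0 °C → rt
Reagents that add atoms: none
Why: Dess–Martin oxidation converts the secondary alcohol into the ketone under neutral, non-aqueous conditions, under which the fully substituted quinone (no free position for conjugate addition) is stable.

Step 9
Reactants: 21 3-ethoxy-6-methyl-5-(3-methylbut-2-en-1-yl)-2-(3-phenylpropanoyl)cyclohexa-2,5-diene-1,4-dione
Product: 23 1-(8-ethoxy-6-hydroxy-2,2,5-trimethyl-2H-chromen-7-yl)-3-phenylpropan-1-one, via quinone methide 22 (not isolated)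
Conditions: pyridine, 90 °C
Reagents that add atoms: none
Why: Classical base-induced isomerization of a prenylquinone to a chromenol: pyridine removes a proton from the ring-bound CH2 of the prenyl group (vinylogous to the future C6 carbonyl), the resulting ortho-quinone methide 22 closes by oxa-6π electrocyclization of the C8a carbonyl oxygen onto the dimethyl-substituted terminus, and aromatization drives the process; only the carbonyl flanked by the prenyl group can close, so the pyran oxygen ends on C8a and the other carbonyl becomes the C6 phenol, while a tertiary amine cannot displace the ethoxy group.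

Step 10
Reactants: 23 1-(8-ethoxy-6-hydroxy-2,2,5-trimethyl-2H-chromen-7-yl)-3-phenylpropan-1-one; 24 3-methylbut-2-en-1-yl acetate (prenyl acetate)
Product: 25 (5S)-8-ethoxy-2,2,5-trimethyl-5-(3-methylbut-2-en-1-yl)-7-(3-phenylpropanoyl)-2H-chromen-6(5H)-one
Conditions: Pd2(dba)3·CHCl3 (2.5 mol %), N,N'-[(1R,2R)-cyclohexane-1,2-diyl]bis[2-(diphenylphosphanyl)benzamide] (6 mol %), Cs2CO3 (1.2 equiv), PhMe, 0 °C → rt
Reagents that add atoms: none
Why: Proposed new method: the zerovalent palladium complex of the chiral diphosphine ionizes prenyl acetate to a cationic π-prenyl palladium species; the cesium phenolate of 23, an ambident nucleophile whose O-prenyl ether is re-ionized by the same catalyst, attacks through C5 (ortho to the phenolate oxygen and methyl-bearing, whereas C7 is blocked and deactivated by the acyl group) at the unsubstituted allyl terminus, and the chiral pocket of the ligand differentiates the two faces of the planar phenolate so that the (5S) quaternary center should form; the product is a push–pull vinylogous ester, which offsets the loss of aromaticity; the closest known reaction types are the palladium-catalyzed intermolecular asymmetric allylic dearomatization of 1-substituted 2-naphthols with this ligand class and the racemic palladium-catalyzed dearomative prenylation of acylphloroglucinols.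

Step 11
Reactants: 25 (5S)-8-ethoxy-2,2,5-trimethyl-5-(3-methylbut-2-en-1-yl)-7-(3-phenylpropanoyl)-2H-chromen-6(5H)-one
Product: 26 (5S)-8-hydroxy-2,2,5-trimethyl-5-(3-methylbut-2-en-1-yl)-7-(3-phenylpropanoyl)-2H-chromen-6(5H)-one
Conditions: LiOH (3 equiv), THF/H2O, 0 °C → rt; then 1 M HCl to pH 3
Reagents that add atoms: lithium hydroxide, [Li+].[OH-]
Why: Hydroxide adds to C8, the β-carbon of the doubly activated alkoxy-enedione, and expels ethoxide (addition–elimination, a vinylogous saponification) to give the triketone enolate, which is protonated on work-up; the quaternary C5 center has no α-hydrogen and cannot epimerize, and the cyclic enol ether at C8a is not a leaving group.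

**Compound list**

1 | propanoyl chloride | CCC(=O)Cl | starting material
2 | ethoxyacetylene (ethoxyethyne) | CCOC#C | starting material
3 | methylketene (prop-1-en-1-one) | CC=C=O | intermediate (not isolated)
4 | (±)-3-ethoxy-4-methylcyclobut-2-en-1-one | CCOC1=CC(=O)C1C | intermediate
5 | allylmagnesium bromide | C=CC[Mg]Br | starting material
6 | (±)-3-ethoxy-4-methyl-1-(prop-2-en-1-yl)cyclobut-2-en-1-ol (formed as its magnesium alkoxide) | CCOC1=CC(O)(CC=C)C1C | intermediate (not isolated)
7 | (±)-4-methyl-3-(prop-2-en-1-yl)cyclobut-2-en-1-one | C=CCC1=CC(=O)C1C | intermediate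
8 | 3-phenylpropanal | O=CCCc1ccccc1 | starting material
9 | lithium ethoxyacetylide | [Li]C#COCC | intermediate (not isolated)
10 | lithium (±)-1-ethoxy-5-phenylpent-1-yn-3-olate | CCOC#CC(O[Li])CCc1ccccc1 | intermediate (not isolated)
11 | (±)-tert-butyl[(1-ethoxy-5-phenylpent-1-yn-3-yl)oxy]dimethylsilane | CCOC#CC(O[Si](C)(C)C(C)(C)C)CCc1ccccc1 | intermediate
12 | (3E)-3-(prop-2-en-1-yl)penta-1,3-dien-1-one (vinylketene) | C/C=C(/C=C=O)CC=C | intermediate (not isolated)
13 | 2-[1-(tert-butyldimethylsilyloxy)-3-phenylpropyl]-3-ethoxy-4-[(2E)-hexa-2,5-dien-3-yl]cyclobut-2-en-1-one (mixture of racemic diastereomers) | CCOC1=C(C(O[Si](C)(C)C(C)(C)C)CCc2ccccc2)C(=O)C1/C(CC=C)=C/C | intermediate (not isolated)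
14 | (3E,5E)-2-[1-(tert-butyldimethylsilyloxy)-3-phenylpropyl]-3-ethoxy-5-(prop-2-en-1-yl)hepta-1,3,5-trien-1-one (dienylketene, ketene-bearing carbon and C5 cis across C3=C4) | O=C=C(C(O[Si](C)(C)C(C)(C)C)CCc1ccccc1)/C(OCC)=C\C(CC=C)=C\C | intermediate (not isolated)
15 | 2-[1-(tert-butyldimethylsilyloxy)-3-phenylpropyl]-3-ethoxy-6-methyl-5-(prop-2-en-1-yl)cyclohexa-2,4-dien-1-one (mixture of racemic diastereomers) | CCOC1=C(C(O[Si](C)(C)C(C)(C)C)CCc2ccccc2)C(=O)C(C)C(CC=C)=C1 | intermediate (not isolated)
16 | (±)-2-[1-(tert-butyldimethylsilyloxy)-3-phenylpropyl]-3-ethoxy-6-methyl-5-(prop-2-en-1-yl)phenol | CCOc1cc(CC=C)c(C)c(O)c1C(O[Si](C)(C)C(C)(C)C)CCc1ccccc1 | intermediate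
17 | 2-methylbut-2-ene | CC=C(C)C | starting material
18 | (±)-2-[1-(tert-butyldimethylsilyloxy)-3-phenylpropyl]-3-ethoxy-6-methyl-5-(3-methylbut-2-en-1-yl)phenol | CCOc1cc(CC=C(C)C)c(C)c(O)c1C(O[Si](C)(C)C(C)(C)C)CCc1ccccc1 | intermediate
19 | (±)-2-[1-(tert-butyldimethylsilyloxy)-3-phenylpropyl]-3-ethoxy-6-methyl-5-(3-methylbut-2-en-1-yl)cyclohexa-2,5-diene-1,4-dione | CCOC1=C(C(O[Si](C)(C)C(C)(C)C)CCc2ccccc2)C(=O)C(C)=C(CC=C(C)C)C1=O | intermediate
20 | (±)-3-ethoxy-2-(1-hydroxy-3-phenylpropyl)-6-methyl-5-(3-methylbut-2-en-1-yl)cyclohexa-2,5-diene-1,4-dione | CCOC1=C(C(O)CCc2ccccc2)C(=O)C(C)=C(CC=C(C)C)C1=O | intermediate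
21 | 3-ethoxy-6-methyl-5-(3-methylbut-2-en-1-yl)-2-(3-phenylpropanoyl)cyclohexa-2,5-diene-1,4-dione | CCOC1=C(C(=O)CCc2ccccc2)C(=O)C(C)=C(CC=C(C)C)C1=O | intermediate
22 | 2-ethoxy-4-hydroxy-5-methyl-6-(3-methylbut-2-en-1-ylidene)-3-(3-phenylpropanoyl)cyclohexa-2,4-dien-1-one (ortho-quinone methide, dimethylvinyl group cis to the ring carbonyl) | CCOC1=C(C(=O)CCc2ccccc2)C(O)=C(C)/C(=C/C=C(C)C)C1=O | intermediate (not isolated)
23 | 1-(8-ethoxy-6-hydroxy-2,2,5-trimethyl-2H-chromen-7-yl)-3-phenylpropan-1-one | CCOc1c(C(=O)CCc2ccccc2)c(O)c(C)c2C=CC(C)(C)Oc12 | intermediate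
24 | 3-methylbut-2-en-1-yl acetate (prenyl acetate) | CC(=O)OCC=C(C)C | starting material
25 | (5S)-8-ethoxy-2,2,5-trimethyl-5-(3-methylbut-2-en-1-yl)-7-(3-phenylpropanoyl)-2H-chromen-6(5H)-one | CC(C)=CC[C@]1(C)C(=O)C(C(=O)CCc2ccccc2)=C(OCC)C2=C1C=CC(C)(C)O2 | intermediate
26 | (5S)-8-hydroxy-2,2,5-trimethyl-5-(3-methylbut-2-en-1-yl)-7-(3-phenylpropanoyl)-2H-chromen-6(5H)-one | CC(C)=CC[C@]1(C)C(=O)C(C(=O)CCc2ccccc2)=C(O)C2=C1C=CC(C)(C)O2 | target

**Totals**

Total step count: 11. Longest linear sequence: 10 steps (steps 1, 2 and 4 to 11; step 3 is the side branch).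

**Steps most likely to fail**

1. Step 10 (proposed new method). What may go wrong: insufficient discrimination of the two faces of the phenolate by the chiral allylpalladium complex, or diversion into O-prenylation or attack at the substituted allyl terminus. Fallback, from 23 back to 26 with known chemistry only: 23 is prenylated with 24 and Cs2CO3 under the achiral zerovalent palladium catalyst Pd(PPh3)4 (racemic dearomative Tsuji–Trost prenylation as practiced on acylphloroglucinols) to give the racemic ethoxy dienone F1. Hydrolysis with LiOH as in step 11 gives the racemic triketone F2. This vinylogous acid is resolved classically by salt formation with 1-phenylethylamine of the appropriate hand and fractional crystallization of the 1-phenylethylammonium salt of the (5S) acid F3 (which diastereomeric salt is the less soluble is to be established on the first run). Treatment of the salt with dilute HCl releases 26.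

2. Step 4 (key step). What may go wrong: thermal loss of silanol from the ortho-hydroxybenzylic silyl ether once the phenol has formed, or consumption of the vinylketene by the product phenol and by dimerization before the hindered alkyne captures it. Fallback, from 7 back to 16, in which the side chain is attached after the annulation: 7 is heated with the unhindered, commercially available alkyne 2 (same benzannulation, 80 °C) to give 5-ethoxy-2-methyl-3-(prop-2-en-1-yl)phenol F4. Its bromomagnesium phenolate (EtMgBr, PhMe) is hydroxyalkylated with aldehyde 8 at the only free ortho position, which lies between OH and OEt, through the chelated magnesium phenolate–aldehyde complex, giving the racemic diol F5. Silylation of both hydroxyls (TBSOTf, 2,6-lutidine) gives the bis-silyl ether F6, and K2CO3 in MeOH cleaves the aryl silyl ether selectively to return 16.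

3. Step 9. What may go wrong: base-induced degradation of the strongly electrophilic acylquinone (enolization of the acyl side chain, attack at the ethoxy-bearing carbon) competing with the desired prototropic shift. Fallback, from 19 back to 23, in which the pyran is closed before the ketone is unveiled: the plain prenylquinone 19 is isomerized in pyridine at 90 °C to the silyl-protected chromenol F7. Bu4NF in THF removes the silyl group to give the racemic ortho-hydroxybenzylic alcohol F8, and MnO2 in CH2Cl2 oxidizes the benzylic alcohol to the chelated aryl ketone 23.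

**Further compounds**

F1 | step 10 | (±)-8-ethoxy-2,2,5-trimethyl-5-(3-methylbut-2-en-1-yl)-7-(3-phenylpropanoyl)-2H-chromen-6(5H)-one | CC(C)=CCC1(C)C(=O)C(C(=O)CCc2ccccc2)=C(OCC)C2=C1C=CC(C)(C)O2
F2 | step 10 | (±)-8-hydroxy-2,2,5-trimethyl-5-(3-methylbut-2-en-1-yl)-7-(3-phenylpropanoyl)-2H-chromen-6(5H)-one | CC(C)=CCC1(C)C(=O)C(C(=O)CCc2ccccc2)=C(O)C2=C1C=CC(C)(C)O2
F3 | step 10 | 1-phenylethylammonium salt of the (5S) enolate of 26 (the cation, a single enantiomer, is drawn without its configuration) | CC([NH3+])c1ccccc1.CC(C)=CC[C@]1(C)C(=O)C(C(=O)CCc2ccccc2)=C([O-])C2=C1C=CC(C)(C)O2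
F4 | step 4 | 5-ethoxy-2-methyl-3-(prop-2-en-1-yl)phenol | CCOc1cc(O)c(C)c(CC=C)c1
F5 | step 4 | (±)-3-ethoxy-2-(1-hydroxy-3-phenylpropyl)-6-methyl-5-(prop-2-en-1-yl)phenol | CCOc1cc(CC=C)c(C)c(O)c1C(O)CCc1ccccc1
F6 | step 4 | (±)-tert-butyl{2-[1-(tert-butyldimethylsilyloxy)-3-phenylpropyl]-3-ethoxy-6-methyl-5-(prop-2-en-1-yl)phenoxy}dimethylsilane | CCOc1cc(CC=C)c(C)c(O[Si](C)(C)C(C)(C)C)c1C(O[Si](C)(C)C(C)(C)C)CCc1ccccc1
F7 | step 9 | (±)-7-[1-(tert-butyldimethylsilyloxy)-3-phenylpropyl]-8-ethoxy-2,2,5-trimethyl-2H-chromen-6-ol | CCOc1c(C(O[Si](C)(C)C(C)(C)C)CCc2ccccc2)c(O)c(C)c2C=CC(C)(C)Oc12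
F8 | step 9 | (±)-8-ethoxy-7-(1-hydroxy-3-phenylpropyl)-2,2,5-trimethyl-2H-chromen-6-ol | CCOc1c(C(O)CCc2ccccc2)c(O)c(C)c2C=CC(C)(C)Oc12
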